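**Easy balance.** By the listed steps, each J consumed stands as X or as Z, so the pool X + Z equals the J lost. With the partition ratio [Z]/[X] called K, X is the pool divided by one plus K.

in all of them: J 0.20 M
- north-west: D 0.18 M; L 0.20 M; temperature 70 °C; the very flask that is asked about, followed so far
- east: D 0.18 M; L 0.20 M; temperature 55 °C; run made earlier
- flask: D 0.180 M; L 0.200 M; temperature 70 °C; time 8.0 d

| run | time / d | X / % | J / % |
|---|---|---|---|
| north-west | 0.250 | 21.0 | 75.5 |
| north-west | 0.833 | 33.0 | 60.0 |
| north-west | 1.25 | 34.2 | 57.9 |
| north-west | 2.08 | 34.9 | 57.5 |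
| north-west | 3.00 | 34.2 | 58.0 |
| north-west | 4.00 | 34.3 | 57.9 |
| north-west | 5.00 | 34.5 | 58.3 |
| east | 0.500 | 17.8 | 79.6 |
| east | 1.67 | 32.3 | 63.8 |
| east | 2.50 | 35.9 | 59.5 |
| east | 4.00 | 36.0 | 58.7 |
| east | 6.00 | 36.7 | 57.9 |
| east | 8.00 | 36.5 | 58.1 |
| east | 10.0 | 36.6 | 58.7 |

(scatter of a reading: 0.3 percentage points)

- oak: at 8.0 d raise the temperature by 15 K, then wait 2.5 d
- ash: at 8.0 d take out 90 % of the X then present, then wait 2.5 d
- birch: change nothing and wait 2.5 d more
- alder: at 8.0 d add D, 100 % of the amount charged, then wait 2.5 d

- removed X is counted in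
- the numbers in the tables scatter by 0.3 percentage points (one standard deviation)
- steps thought possible: J + D -> X; X <-> Z; D + L -> E
- additions bring no volume worth counting

- X, in percent of the J first charged, at 8.0 d
- which option adds most X ("none" when 2 percentage points or less is all one gets) (oak / ash / birch / alder / none)
- X present, with what was taken out counted in, in percent of the J first charged, after oak
- X present, with what was taken out counted in, in percent of the J first charged, after birch

**Which numbers matter.** Time matters little in the north-west run: X reads 34.9 % at 2.08 d and 34.5 % at 5.00 d. A point of error in the pool moves X by less than a point. K needs care: Z is read as a difference of readings, and oak and ash both act through K.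

**The numbers.** Over the last 4 north-west readings the pool averages 42.1 % and X 34.5 %, so the partition ratio [Z]/[X] reads 0.220. The east run gives 0.143. Taking the same factor over another 15 K gives K as 0.341, so this reckoning, with the pool held, puts X after oak at 31.4 %. For ash, the same reckoning lets the remaining pool repartition by K, for a gain of 5.6 percentage points. To beat that in this reckoning, alder needs 7.60 % of its D on J. The first charge put 46.8 % there.

**The forecast.** It gives 34.4 % now and after birch, 31.6 % after oak (against 31.4 % here) and alder as best, reading that the stall “points to D being used up”.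

**The flask.** The flask gives 34.7 % now, 34.7 % after birch, 32.2 % after oak, and gains of 5.4 points for ash and 27 points for alder. D, the limiting reagent, stands at 0 % of its charge after 8.00 d. K on 34.7 % puts Z at 7.63 %, and the flask holds 7.28 %.

    J + D → X, rate k1*[J]^2*[D]^0.5 (k = 0.0140 M⁻¹·⁵ min⁻¹, Ea = 65.0 kJ mol⁻¹)
    X ⇌ Z (K = 0.210, k = 0.00350 min⁻¹, Ea = 112 kJ mol⁻¹, ΔH = 25.0 kJ mol⁻¹)
    D + L → E (k = 0.0110 M⁻¹ min⁻¹, Ea = 64.0 kJ mol⁻¹)
    (constants at 70 °C)

The neighbour charged with 0.45 M of D keeps 9.17 % of its J, a pool of 90.8 %. Divided by one plus K, that pool gives X as 74.5 %, and the neighbour holds 75.1 %.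

The readings are simulated with constants of no real substance; the scatter is artificial.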